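**Retrosynthetic overview**

- The strategy rests on one feature: C3 of one indole is bonded both to C3a of its own benzene ring and to the bridge CH2 carbon, which is also bonded to C3' of the other indole. This C3a–C3–CH2–C3' array is what results when an aryl group and an indolyl group are added to the two carbons of a propargyl triple bond.
- Last disconnection: the second indole is the aromatic tautomer of a 3-(indol-3-ylmethylidene)indoline, reached by a 1,3-hydrogen shift from C2 to the bridge carbon.
- Key disconnection: C3–C3a and bridge carbon–C3' are formed in one palladium-catalysed operation from an N-propargyl-N-tert-prenyl-2-bromoaniline and a 1-tert-prenyl-3-indolylboronate (5-exo-dig carbopalladation, Suzuki termination).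
- Both N–C(quaternary) bonds are made beforehand on simple amines (2-bromoaniline, indoline) by copper-catalysed tert-propargylation and semi-hydrogenation.
- Ring order: the first indole is completed from indoline before the key step; the five-membered nitrogen ring of the second indole closes in the key step and becomes aromatic in the last step.

Key step: step 9

Remark on the chemistry: the target has no stereocentre and no stereogenic alkene; the E geometry of the key-step product is transient and is erased in the last step.

**Route**

Step 1
Reactants: 1 2-bromoaniline; 2 3-chloro-3-methylbut-1-yne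
Product: 3 2-bromo-N-(2-methylbut-3-yn-2-yl)aniline
Conditions: CuCl (10 mol %), Et3N, THF, 0 °C to rt
Reagents that add atoms: none
Why: Copper-catalysed propargylic amination of a tertiary propargyl chloride (Hennion-type substitution) forms the N–C(quaternary) bond that a direct SN2 reaction cannot, and the crowded product should not react a second time.

Step 2
Reactants: 3 2-bromo-N-(2-methylbut-3-yn-2-yl)aniline
Product: 4 2-bromo-N-(2-methylbut-3-en-2-yl)aniline
Conditions: H2 (1 atm), Pd/CaCO3 poisoned with Pb(OAc)2, quinoline, EtOAc, rt, stopped after 1 equiv H2
Reagents that add atoms: none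
Why: Lindlar semi-hydrogenation should stop at the terminal alkene on the quinoline-poisoned catalyst and leave the aryl bromide untouched.

Step 3
Reactants: 4 2-bromo-N-(2-methylbut-3-en-2-yl)aniline
Product: 5 2-bromo-N-(2-methylbut-3-en-2-yl)-N-(prop-2-yn-1-yl)aniline
Conditions: propargyl bromide (80% in toluene, 3 equiv, in portions), K2CO3, KI (cat.), DMF, 80 °C
Reagents that add atoms: propargyl bromide (3-bromoprop-1-yne), C#CCBr
Why: SN2 N-alkylation (iodide-assisted) with a slim, highly reactive propargylic halide; the tert-alkyl group twists nitrogen out of conjugation with the ring, so it should keep amine-like nucleophilicity despite the crowding.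

Step 4
Reactants: 6 indoline; 2 3-chloro-3-methylbut-1-yne
Product: 7 1-(2-methylbut-3-yn-2-yl)indoline
Conditions: CuCl (10 mol %), Et3N, THF, 0 °C to rt
Reagents that add atoms: none
Why: The same copper-catalysed propargylic amination, applied to indoline because its sp3 nitrogen is a far better nucleophile than an indole nitrogen.

Step 5
Reactants: 7 1-(2-methylbut-3-yn-2-yl)indoline
Product: 8 1-(2-methylbut-3-en-2-yl)indoline
Conditions: H2 (1 atm), Pd/CaCO3 poisoned with Pb(OAc)2, quinoline, EtOAc, rt, stopped after 1 equiv H2
Reagents that add atoms: none
Why: Lindlar semi-hydrogenation of the terminal alkyne to the vinyl group of the tert-prenyl substituent.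

Step 6
Reactants: 8 1-(2-methylbut-3-en-2-yl)indoline
Product: 9 1-(2-methylbut-3-en-2-yl)-1H-indole
Conditions: activated MnO2 (excess), CH2Cl2, rt
Reagents that add atoms: none
Why: Oxidative dehydrogenation of an indoline to the indole is driven by aromatisation, and the isolated vinyl group is inert to MnO2.

Step 7
Reactants: 9 1-(2-methylbut-3-en-2-yl)-1H-indole
Product: 10 3-bromo-1-(2-methylbut-3-en-2-yl)-1H-indole
Conditions: NBS (1.0 equiv), THF, −78 to 0 °C, dark; used without storage
Reagents that add atoms: N-bromosuccinimide, O=C1CCC(=O)N1Br
Why: Electrophilic aromatic bromination at C3, the most nucleophilic position of an N-alkylindole, should be far faster at low temperature than addition to the monosubstituted alkene.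

Step 8
Reactants: 10 3-bromo-1-(2-methylbut-3-en-2-yl)-1H-indole
Product: 12 1-(2-methylbut-3-en-2-yl)-3-(4,4,5,5-tetramethyl-1,3,2-dioxaborolan-2-yl)-1H-indole, via 3-lithioindole 11 (not isolated)
Conditions: n-BuLi (1.1 equiv), THF, −78 °C; then 2-isopropoxy-4,4,5,5-tetramethyl-1,3,2-dioxaborolane, −78 °C to rt; aq. NH4Cl
Reagents that add atoms: 2-isopropoxy-4,4,5,5-tetramethyl-1,3,2-dioxaborolane, CC(C)OB1OC(C)(C)C(C)(C)O1
Why: Bromine–lithium exchange at −78 °C followed by trapping with the borate ester (lithiation–borylation) should intercept the 3-lithio species before it can migrate to C2, which the bulky N-substituent also shields.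

Step 9
Reactants: 5 2-bromo-N-(2-methylbut-3-en-2-yl)-N-(prop-2-yn-1-yl)aniline; 12 1-(2-methylbut-3-en-2-yl)-3-(4,4,5,5-tetramethyl-1,3,2-dioxaborolan-2-yl)-1H-indole
Product: 15 (E)-1-(2-methylbut-3-en-2-yl)-3-{[1-(2-methylbut-3-en-2-yl)-1H-indol-3-yl]methylidene}indoline, via arylpalladium bromide 13 (not isolated), via vinylpalladium bromide 14 (not isolated)
Conditions: Pd(OAc)2 (5 mol %), PPh3 (15 mol %), K3PO4 (3 equiv), 12 (1.5 equiv, added in portions), 1,4-dioxane–H2O 9:1, 90 °C, argon
Reagents that add atoms: none
Why: Zerovalent palladium formed from Pd(OAc)2 and PPh3 inserts into the C–Br bond of 5 to give 13, whose aryl group adds syn across the propargyl triple bond in a 5-exo-dig closure that forms C3–C3a and the five-membered nitrogen ring and leaves palladium on the former terminal carbon in 14. The only β-position of that carbon is the fully substituted C3, so β-hydride elimination is impossible and 14 should persist until it transmetalates with the phosphate-activated boronate 12; reductive elimination then forms the bridge carbon–C3' bond. The closest known reaction type is the domino intramolecular carbopalladation/Suzuki coupling of 2-halo-N-propargylanilines with boronic acids, which gives 3-(arylmethylidene)indolines. No stereocentre is created; the alkene should be E because syn addition places palladium, and after stereoretentive coupling the indolyl group, cis to C3a. Two selectivities are needed: insertion of the alkyne rather than the tert-prenyl vinyl group, secured because a triple bond binds and inserts faster and the rival 5-exo-trig closure would have to form its bond at a vinyl carbon directly attached to the quaternary N–CMe2 centre, and cyclisation before intermolecular transmetalation, secured by the intramolecular nature of the insertion and helped by portionwise addition of 12. The E geometry also keeps palladium in 14 on the benzo side, away from the N-substituent, so a second insertion into the tert-prenyl alkene is geometrically excluded.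

Step 10
Reactants: 15 (E)-1-(2-methylbut-3-en-2-yl)-3-{[1-(2-methylbut-3-en-2-yl)-1H-indol-3-yl]methylidene}indoline
Product: 16 polonidine A, bis[1-(2-methylbut-3-en-2-yl)-1H-indol-3-yl]methane
Conditions: KOtBu (0.3 equiv), DMSO, rt, argon
Reagents that add atoms: none
Why: Base-catalysed prototropic 1,3-hydrogen shift from C2 to the bridge carbon is driven by aromatisation of the new pyrrole ring; 15 has no other acidic C–H, and the tert-prenyl groups carry no allylic hydrogen and cannot isomerise.

**Compound list**

1 | 2-bromoaniline | Nc1ccccc1Br | starting material
2 | 3-chloro-3-methylbut-1-yne | C#CC(C)(C)Cl | starting material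
3 | 2-bromo-N-(2-methylbut-3-yn-2-yl)aniline | C#CC(C)(C)Nc1ccccc1Br | intermediate
4 | 2-bromo-N-(2-methylbut-3-en-2-yl)aniline | C=CC(C)(C)Nc1ccccc1Br | intermediate
5 | 2-bromo-N-(2-methylbut-3-en-2-yl)-N-(prop-2-yn-1-yl)aniline | C=CC(C)(C)N(CC#C)c1ccccc1Br | intermediate
6 | indoline | C1Cc2ccccc2N1 | starting material
7 | 1-(2-methylbut-3-yn-2-yl)indoline | C#CC(C)(C)N1CCc2ccccc21 | intermediate
8 | 1-(2-methylbut-3-en-2-yl)indoline | C=CC(C)(C)N1CCc2ccccc21 | intermediate
9 | 1-(2-methylbut-3-en-2-yl)-1H-indole | C=CC(C)(C)n1ccc2ccccc21 | intermediate
10 | 3-bromo-1-(2-methylbut-3-en-2-yl)-1H-indole | C=CC(C)(C)n1cc(Br)c2ccccc21 | intermediate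
11 | 3-lithio-1-(2-methylbut-3-en-2-yl)-1H-indole (not isolated) | [Li]c1cn(C(C)(C)C=C)c2ccccc12 | intermediate
12 | 1-(2-methylbut-3-en-2-yl)-3-(4,4,5,5-tetramethyl-1,3,2-dioxaborolan-2-yl)-1H-indole | C=CC(C)(C)n1cc(B2OC(C)(C)C(C)(C)O2)c2ccccc21 | intermediate
13 | {2-[(2-methylbut-3-en-2-yl)(prop-2-yn-1-yl)amino]phenyl}palladium bromide, phosphine ligands omitted (not isolated) | C=CC(C)(C)N(CC#C)c1ccccc1[Pd]Br | intermediate
14 | (E)-{[1-(2-methylbut-3-en-2-yl)indolin-3-ylidene]methyl}palladium bromide, phosphine ligands omitted (not isolated) | C=CC(C)(C)N1C/C(=C/[Pd]Br)c2ccccc21 | intermediate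
15 | (E)-1-(2-methylbut-3-en-2-yl)-3-{[1-(2-methylbut-3-en-2-yl)-1H-indol-3-yl]methylidene}indoline | C=CC(C)(C)N1C/C(=C/c2cn(C(C)(C)C=C)c3ccccc23)c2ccccc21 | intermediate
16 | polonidine A, bis[1-(2-methylbut-3-en-2-yl)-1H-indol-3-yl]methane | C=CC(C)(C)n1cc(Cc2cn(C(C)(C)C=C)c3ccccc23)c2ccccc21 | target

**Totals**

Total step count: 10.
Longest linear sequence: 7 steps (indoline 6 to 16 through steps 4, 5, 6, 7, 8, 9 and 10).

**Steps most likely to fail**

1. Step 9. The arylpalladium intermediate may be diverted before it inserts the alkyne, either by 5-exo-trig insertion into the tert-prenyl vinyl group or by direct coupling with the boronate. The electron-rich boronate may also be consumed by protodeboronation in the hot aqueous base. Fallback: the bridge is built without palladium, setting out from 9 and coming back to the route at 16. Two equivalents of 9 are condensed with one equivalent of 37% aqueous formaldehyde under mild acid catalysis (AcOH cat., EtOH–H2O, rt). Electrophilic substitution at C3 should give [1-(2-methylbut-3-en-2-yl)-1H-indol-3-yl]methanol F1 in the flask. F1 is then substituted at its benzylic carbon by the second molecule of 9 under the same catalysis (double Friedel–Crafts hydroxyalkylation/alkylation, the standard bis(indolyl)methane synthesis), which gives 16 directly. The acid is kept weak so that the N-tert-prenyl groups are not ionised.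

2. Step 3. Alkylation at a nitrogen flanked by a tert-alkyl group and an ortho-bromoaryl ring may be slow or incomplete, while propargyl bromide decomposes on prolonged heating. Fallback: setting out from 4 and coming back at 5, the nitrogen is alkylated as its anion with an alkyne whose acidic C–H is masked. Compound 4 is treated with NaH in DMF (0 °C to rt) and 3-bromo-1-(trimethylsilyl)prop-1-yne. The silyl cap prevents proton transfer from the electrophile to the basic nitrogen, and the reaction should give 2-bromo-N-(2-methylbut-3-en-2-yl)-N-[3-(trimethylsilyl)prop-2-yn-1-yl]aniline F2. Desilylation of F2 with K2CO3 in MeOH at rt then gives 5.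

3. Step 8. Lithium may migrate from C3 to C2 if the lithio species warms before trapping, and the pinacol boronate may undergo protodeboronation during work-up and chromatography. Fallback: no boron compound is isolated, setting out from 10 and coming back at 15. Bromide 10 is lithiated as before to 11 and transmetalated at −78 °C with ZnCl2 to give [1-(2-methylbut-3-en-2-yl)-1H-indol-3-yl]zinc chloride F3. F3 is used at once with 5 and Pd(PPh3)4 in THF at 60 °C. The same 5-exo-dig carbopalladation through 13 and 14 is then terminated by Negishi coupling under anhydrous conditions and should give 15.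

**Further compounds**

F1 | step 9 | [1-(2-methylbut-3-en-2-yl)-1H-indol-3-yl]methanol | C=CC(C)(C)n1cc(CO)c2ccccc21
F2 | step 3 | 2-bromo-N-(2-methylbut-3-en-2-yl)-N-[3-(trimethylsilyl)prop-2-yn-1-yl]aniline | C=CC(C)(C)N(CC#C[Si](C)(C)C)c1ccccc1Br
F3 | step 8 | [1-(2-methylbut-3-en-2-yl)-1H-indol-3-yl]zinc chloride | C=CC(C)(C)n1cc([Zn]Cl)c2ccccc21
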